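**Retrosynthetic overview**
1. The target is a hexasubstituted acylphloroglucinol. Its acid- and Claisen-sensitive geranyl ether is made last by cutting it at OCH2–CH= into an aryloxyacetic acid and an E-alkenyl iodide, joined by a protecting-group-free nickel/photoredox decarboxylative C(sp3)–C(sp2) coupling.
2. Enabling feature: the ether CH2 sits on the oxygen of ring C4 (between C3–CH3 and C5–acetyl), so a radical on it is α-oxygen-stabilised and is released from a CH2–CO2H handle by loss of CO2. The C2–OH and C6–OH are each locked in a six-membered hydrogen bond to an ortho ketone C=O, and the benzene ring has no C–H left, so nothing else competes.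
3. The alkenyl iodide comes from 6-methylhept-5-en-1-yne by zirconium-catalysed syn-methylalumination and iodination, which sets the E-trisubstituted alkene and its methyl group. The enyne comes from homoprenyl bromide and acetylide.
4. The acid comes from 2-methylphloroglucinol: Friedel–Crafts acylation with (R)-2-methylbutanoyl chloride (the two free ring positions are equivalent), alkylation of the para hydroxyl with methyl bromoacetate (this fixes which oxygen becomes the ether), C-acetylation at the last ring C–H, and saponification.
5. No ring is formed: the benzene ring is bought, and the single stereocentre is bought with (R)-2-methylbutanoic acid.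

Key step: step 8

Remark: the single stereocentre of the target has the R configuration; (R)-2-methylbutanoic acid and 2-methylphloroglucinol are taken as purchasable.

**Route**

Step 1
Reactants: 1 (R)-2-methylbutanoic acid
Product: 2 (R)-2-methylbutanoyl chloride
Conditions: (COCl)2 (1.2 equiv), DMF (cat.), CH2Cl2, 0 °C → rt; concentrate, use crude
Reagents that add atoms: oxalyl chloride, ClC(=O)C(=O)Cl
Why: Acyl chloride formation through the Vilsmeier-type chloroiminium catalyst is base-free, so no ketene can form and the (R)-centre taken from 1 should be kept.

Step 2
Reactants: 2 (R)-2-methylbutanoyl chloride; 3 2-methylbenzene-1,3,5-triol (2-methylphloroglucinol)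
Product: 4 (2R)-2-methyl-1-(2,4,6-trihydroxy-3-methylphenyl)butan-1-one
Conditions: AlCl3 (4 equiv), CH2Cl2/PhNO2, 0 °C → rt; then ice/1 M HCl
Reagents that add atoms: none
Why: Friedel–Crafts C-acylation of a ring activated by three hydroxyls, in which the two free ring carbons of 3 are equivalent by symmetry, the first acyl group deactivates the ring against a second acylation, and the stereocentre should come unchanged from 2 because the acylium ion is formed without base at low temperature.

Step 3
Reactants: 4 (2R)-2-methyl-1-(2,4,6-trihydroxy-3-methylphenyl)butan-1-one; 5 methyl bromoacetate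
Product: 6 methyl 2-{3,5-dihydroxy-2-methyl-4-[(2R)-2-methylbutanoyl]phenoxy}acetate
Conditions: K2CO3 (1.05 equiv), 5 (1.0 equiv), acetone, 0 °C → rt
Reagents that add atoms: none
Why: Williamson ether synthesis with one equivalent of weak base, in which the C4–OH para to the ketone is the most acidic hydroxyl and is not hydrogen-bonded to the carbonyl, so its phenoxide should be the one alkylated at oxygen by the α-bromo ester.

Step 4
Reactants: 6 methyl 2-{3,5-dihydroxy-2-methyl-4-[(2R)-2-methylbutanoyl]phenoxy}acetate
Product: 7 methyl 2-{2-acetyl-3,5-dihydroxy-6-methyl-4-[(2R)-2-methylbutanoyl]phenoxy}acetate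
Conditions: Ac2O (1.5 equiv), BF3·OEt2 (4 equiv), CH2Cl2, 0 °C → rt; then H2O/MeOH, 40 °C
Reagents that add atoms: acetic anhydride, CC(=O)OC(C)=O
Why: Friedel–Crafts C-acetylation at the only ring carbon still bearing hydrogen, which is activated by two ortho oxygens and one para oxygen; the aryl ether and methyl ester should tolerate BF3, and the α-stereocentre is expected to hold because enolisation would need a tetrasubstituted enol next to a di-ortho-substituted ring.

Step 5
Reactants: 7 methyl 2-{2-acetyl-3,5-dihydroxy-6-methyl-4-[(2R)-2-methylbutanoyl]phenoxy}acetate
Product: 8 2-{2-acetyl-3,5-dihydroxy-6-methyl-4-[(2R)-2-methylbutanoyl]phenoxy}acetic acid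
Conditions: LiOH·H2O (4 equiv), THF/H2O (3:1), 0 °C → rt; then 1 M HCl to pH 2
Reagents that add atoms: lithium hydroxide, [Li+].[OH-]; water, O
Why: Saponification of an activated α-aryloxy ester is fast at 0 °C, and under base the ring is a phenoxide that turns both ketones into vinylogous carboxylates, which should suppress enolisation at the stereocentre and aldol closure of the side chain onto the acetyl group.

Step 6
Reactants: 9 5-bromo-2-methylpent-2-ene
Product: 10 6-methylhept-5-en-1-yne
Conditions: lithium acetylide–ethylenediamine complex (1.5 equiv), DMSO, 10 °C → rt; distil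
Reagents that add atoms: lithium acetylide–ethylenediamine complex, [Li]C#C.NCCN
Why: SN2 alkynylation of a primary bromide by acetylide in a dipolar aprotic solvent, with the trisubstituted alkene inert.

Step 7
Reactants: 10 6-methylhept-5-en-1-yne
Product: 12 (E)-1-iodo-2,6-dimethylhepta-1,5-diene, via (E)-alkenyldimethylalane 11 (not isolated)
Conditions: Me3Al (2 equiv), Cp2ZrCl2 (0.25 equiv), CH2Cl2, rt; then I2 (1.2 equiv), THF, −30 → 0 °C; aq. Na2S2O3
Reagents that add atoms: trimethylaluminium, C[Al](C)C; iodine, II
Why: Zirconium-catalysed carboalumination (syn-methylalumination) of the terminal alkyne places Al on the terminal carbon and CH3 on the internal carbon on the same face, and iodinolysis of the C–Al bond with retention should give the E-iodide while the remote trisubstituted alkene stays untouched.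

Step 8
Reactants: 8 2-{2-acetyl-3,5-dihydroxy-6-methyl-4-[(2R)-2-methylbutanoyl]phenoxy}acetic acid; 12 (E)-1-iodo-2,6-dimethylhepta-1,5-diene
Product: 13 (2R)-1-{3-acetyl-4-[(2E)-3,7-dimethylocta-2,6-dien-1-yloxy]-2,6-dihydroxy-5-methylphenyl}-2-methylbutan-1-one (target)
Conditions: 12 (1.5 equiv), Ir[dF(CF3)ppy]2(dtbbpy)PF6 (1 mol%), NiCl2·glyme (5 mol%), dtbbpy (5 mol%), Cs2CO3 (0.55 equiv), degassed DMSO, blue LEDs (450 nm), rt
Reagents that add atoms: none
Why: The caesium carboxylate of 8 is oxidised by the photoexcited Ir(III) complex and loses CO2 to give the aryloxymethyl radical (stabilised by the ether oxygen on ring C4), while Ni(0)/dtbbpy inserts into the C–I bond of 12; capture of the radical by the alkenyl–Ni(II) species and reductive elimination from Ni(III) forge the OCH2–CH= bond, and Ir(II) returns Ni(I) to Ni(0). The closest known reaction type is the metallaphotoredox decarboxylative cross-coupling of α-oxy carboxylic acids with alkenyl iodides. No ring is closed and no stereocentre is created; the E geometry fixed in step 7 should be carried through because oxidative addition and reductive elimination at the sp2 carbon go with retention, and the (R)-centre is remote from every radical and basic site. The step needs chemoselectivity for the carboxylate over two phenols, two ketones and the product's allylic aryl ether: the CO2H is far more acidic than the phenols, so 0.55 equiv of Cs2CO3 should ionise only it; the C2–OH and C6–OH are each held in a six-membered hydrogen bond to an ortho C=O, which makes them poor hydrogen-atom donors and hard to oxidise; and the ring has no C–H left for radical attack. An excess of 12 should keep the nickel engaged with the iodide and away from the newly formed geranyl ether.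

**Compound list**
1 | (R)-2-methylbutanoic acid | CC[C@@H](C)C(=O)O | starting material
2 | (R)-2-methylbutanoyl chloride | CC[C@@H](C)C(=O)Cl | intermediate
3 | 2-methylbenzene-1,3,5-triol (2-methylphloroglucinol) | Cc1c(O)cc(O)cc1O | starting material
4 | (2R)-2-methyl-1-(2,4,6-trihydroxy-3-methylphenyl)butan-1-one | CC[C@@H](C)C(=O)c1c(O)c(C)c(O)cc1O | intermediate
5 | methyl bromoacetate | COC(=O)CBr | starting material
6 | methyl 2-{3,5-dihydroxy-2-methyl-4-[(2R)-2-methylbutanoyl]phenoxy}acetate | CC[C@@H](C)C(=O)c1c(O)c(C)c(OCC(=O)OC)cc1O | intermediate
7 | methyl 2-{2-acetyl-3,5-dihydroxy-6-methyl-4-[(2R)-2-methylbutanoyl]phenoxy}acetate | CC[C@@H](C)C(=O)c1c(O)c(C)c(OCC(=O)OC)c(C(C)=O)c1O | intermediate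
8 | 2-{2-acetyl-3,5-dihydroxy-6-methyl-4-[(2R)-2-methylbutanoyl]phenoxy}acetic acid | CC[C@@H](C)C(=O)c1c(O)c(C)c(OCC(=O)O)c(C(C)=O)c1O | intermediate
9 | 5-bromo-2-methylpent-2-ene | CC(C)=CCCBr | starting material
10 | 6-methylhept-5-en-1-yne | C#CCCC=C(C)C | intermediate
11 | (E)-(2,6-dimethylhepta-1,5-dien-1-yl)dimethylalane | C[Al](C)/C=C(\C)CCC=C(C)C | intermediate
12 | (E)-1-iodo-2,6-dimethylhepta-1,5-diene | I/C=C(\C)CCC=C(C)C | intermediate
13 | (2R)-1-{3-acetyl-4-[(2E)-3,7-dimethylocta-2,6-dien-1-yloxy]-2,6-dihydroxy-5-methylphenyl}-2-methylbutan-1-one | CC[C@@H](C)C(=O)c1c(O)c(C)c(OC/C=C(\C)CCC=C(C)C)c(C(C)=O)c1O | target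

**Step count and risks**

Total step count: 8. Longest linear sequence: 6 steps (steps 1, 2, 3, 4, 5 and 8).

Steps most likely to fail:

1. Step 8. Possible failure processes are quenching of the excited photocatalyst by phenoxide formed through proton exchange with the carboxylate, hydrogen-atom transfer to the aryloxymethyl radical (simple reduction of the handle), sequestration of nickel by the hydroxy-ketone chelating sites, or ionisation of the newly formed allylic aryl ether by low-valent nickel. The fallback sets out from 8 and comes back at 13. Acid 8 would be condensed with N-hydroxyphthalimide (DIC, cat. DMAP, CH2Cl2) to the redox-active ester 1,3-dioxoisoindolin-2-yl 2-{2-acetyl-3,5-dihydroxy-6-methyl-4-[(2R)-2-methylbutanoyl]phenoxy}acetate F1. This ester would then be joined to 12 in a light- and base-free nickel-catalysed reductive decarboxylative alkenylation (NiBr2·glyme, dtbbpy, Zn, DMA, rt, or the electrochemical variant of this coupling) to give 13 directly.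

2. Step 3. Possible failure processes are loss of site selectivity in the O-alkylation: alkylation at a carbonyl-bonded hydroxyl, double alkylation, or C-alkylation at the free ring carbon. The fallback sets out from 4 and comes back at 6. It is a Mitsunobu etherification of 4 with methyl glycolate (PPh3, DIAD, THF, 0 °C), in which only the most acidic, non-chelated para hydroxyl should act as the pronucleophile. This fallback makes no new compound (F0).

3. Step 4. Possible failure processes are erosion of configuration at the α-stereocentre through the boron-chelated ketone, or loss of the glycolate ether or ester under the Lewis acid. The fallback sets out from 6 and comes back at 7. It is a Houben–Hoesch reaction of 6 with acetonitrile (ZnCl2, HCl gas, Et2O, 0 °C) to give the ketiminium salt methyl 2-{3,5-dihydroxy-2-(1-iminoethyl)-6-methyl-4-[(2R)-2-methylbutanoyl]phenoxy}acetate hydrochloride F2, which would be hydrolysed in warm water to 7. The electrophile is a nitrilium ion and no anhydride or boron Lewis acid is present; any ester hydrolysed on the way would give 8 and only anticipate step 5.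

Further compounds
F1 | step 8 | 1,3-dioxoisoindolin-2-yl 2-{2-acetyl-3,5-dihydroxy-6-methyl-4-[(2R)-2-methylbutanoyl]phenoxy}acetate | CC[C@@H](C)C(=O)c1c(O)c(C)c(OCC(=O)ON2C(=O)c3ccccc3C2=O)c(C(C)=O)c1O
F0 | step 3 | none | none
F2 | step 4 | methyl 2-{3,5-dihydroxy-2-(1-iminoethyl)-6-methyl-4-[(2R)-2-methylbutanoyl]phenoxy}acetate hydrochloride | CC[C@@H](C)C(=O)c1c(O)c(C)c(OCC(=O)OC)c(C(C)=[NH2+])c1O.[Cl-]
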